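Atom numbering follows the flavanone convention (O1, C2, C3, C4, C4a, C5 to C8, C8a; ring B positions primed). Compound numbers are those of the steps and the compound list below.

## Analysis of the target

Target 20 is a dihydroflavonol 3-methyl ether: a chroman-4-one in which ring A is fused to the dihydropyranone ring C. Ring B, a 3-hydroxy-4-methoxyphenyl group, sits on C2, and there is a methoxy group on C3, hydroxyls on C5 and C6 and a methoxy group on C7; C8 is the only free position of ring A. There are two stereocentres, C2 (R) and C3 (R), adjacent and trans, with the aryl and methoxy groups both equatorial. This is the thermodynamically preferred arrangement, so C3 can be set from C2, but C2 must be set absolutely. Ring C is a β-aryloxy ketone: an enolate at C3 can expel the O1 phenoxide, which opens the ring and erases C2, and base also epimerises C3 and leads towards the flavonol. The free 5,6-dihydroxy unit is oxidation-prone and should appear only at the end. The real difficulty is the oxygen pattern: three phenols and four methyl ethers must end up in fixed places, and the aliphatic 3-methoxy group must survive the unveiling of O5. The strategy rests on one feature: C2 is a CH between O1 and ring B, that is, the carbon of an aryl arylmethyl ether, and C3 is the carbon next to the C4 carbonyl. A carbene at C3, generated from a diazomethyl ketone on C4, can therefore insert into the C2-H bond, forming C2-C3, closing ring C and creating C2 in one event.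

## Retrosynthetic reasoning

**O5-methyl bond (20 to 19).** The methyl on O5 is removed last. O5 must travel as a methyl ether, because a free hydroxyl or a more reactive ether ortho to the diazoketone would intercept the carbene. Its peri position to the C4 carbonyl allows a chelation-controlled cleavage that the other three methyl ethers do not share.

**Two O-benzyl bonds (19 to 18).** O6 and O3' are carried as benzyl ethers. They survive every earlier step and come off by neutral hydrogenolysis, which touches neither stereocentre.

**C3-O bond and its methyl (18 to 17 to 15 to 14).** The oxygen at C3 cannot ride on the carbene carbon, so it is added after ring closure. The C4 ketone of 14 gives silyl enol ether 15 and oxidation takes place on the face away from the C2 aryl group, through epoxide 16. C3 is therefore set by the substrate, and the hydroxyl of 17 is methylated without base.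

**C2-C3 bond (14 to 13), the key disconnection.** This is the only bond of ring C whose formation turns a prochiral CH2 into C2. No stereocentre has to be carried before the ring exists, and the racemising chalcone-flavanone equilibrium is avoided. The forward reaction must choose C-H insertion over attack on the ether oxygen and must pick one of two enantiotopic hydrogens.

**C3-C4 bond (13 to 10 and 11).** The diazo carbon of 11 is acylated by acid chloride 12. Acid 10 has two ortho substituents, so it is activated as the acid chloride under neutral conditions; a mixed carbonic anhydride would be attacked at its less hindered carbonyl.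

**O1-C2 bond (10 to 9 to 6 and 8).** A Williamson etherification joins the two aromatic halves. The aldehyde of 9 is a placeholder for the acid because ortho-formylation delivers it directly. Bromide 8 comes from commercial alcohol 7.

**Ring A carbon and oxygen (6 to 4 to 2 to 1).** The formyl carbon is put on by ortho-formylation of phenol 4, whose two ortho positions are equivalent by symmetry. The phenol oxygen comes from the aldehyde of 2 by Baeyer-Villiger oxidation, and 2 is the benzyl ether of syringaldehyde 1, which already holds the 5,6,7-oxygen pattern in differentiated form.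

## Alternatives that were turned down

**Alternative 1: ring A built last by photochemical benzannulation.**
- Disconnection: C5-C6, C7-C8 and C4a-C5. This leaves diazoacetyl dihydropyranone A2, which already holds C2 and C3, and alkyne A3.
- Key step: irradiation of A2 causes Wolff rearrangement to a vinylketene. This adds A3 in a [2+2] sense, the cyclobutenone opens, and six-electron closure gives phenol A1.
- For: O5 emerges as a free hydroxyl, so no late demethylation is needed; on that point it is stronger than the chosen route. Both stereocentres exist before the arene, and there is no competition between C-H insertion and ylide formation.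
- Against: O6 and O7 arrive as two identical tert-butyl ethers, while 20 needs 6-OH beside 7-OMe. After their removal a 7-selective methylation among four phenols of a base-sensitive dihydroflavonol would be required. A2 is a cross-conjugated alkoxy enone with photochemistry of its own under the same light. Making A2 enantiopure is a synthesis in itself, and A3 loses isobutene easily.
- Comparison: the chosen route takes a differentiated ring A from a commodity arene and pays for it with one chelation-controlled ether cleavage.

**Alternative 2: copper-catalysed closure of O1 to C8a.**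
- Disconnection: the aryl ether bond O1-C8a, leading to open-chain bromoaryl diol A5.
- Key step: with CuI, 1,10-phenanthroline and Cs2CO3 the C2 alkoxide couples with the aryl bromide through monovalent copper to give flavan-4-ol A4. Oxidation of its C4 carbinol would give 18, so the end game would be shared.
- For: C2 and C3 are fixed in the open chain by well-understood acyclic methods, with the 3-methoxy group already present. The ring closure cannot touch either centre and no flavanone is ever enolised. On stereochemical security this is stronger than the chosen route.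
- Against: A5 has three contiguous oxygenated carbons between two arenes and a bromine on a pentasubstituted ring, so more steps are needed to reach it than the seven to 13. The bromide is electron-rich and ortho-substituted, so the coupling needs heat and carbonate in the presence of a free benzylic carbinol. A separate oxidation follows.
- Comparison: the chosen route offers one catalytic ring closure from a simple ether, at the price of less certain enantiocontrol and two late steps for O3.

**Alternative 3: reductive pinacol union of C3 and C4.**
- Disconnection: the C3-C4 bond, leading to dialdehyde A7.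
- Key step: SmI2 reduces the aryl aldehyde to a ketyl, which adds to the tethered aliphatic aldehyde. Samarium bridges both oxygens and gives the 3,4-cis diol A6.
- For: the C3 oxygen comes with the ring, under neutral conditions, with the relative configuration set by chelation.
- Against: in A7, C2 carries aryl, aryloxy and formyl groups and is easily epimerised. SmI2 cleaves C-O bonds next to a carbonyl, so a ketyl on the aliphatic aldehyde would expel the aryloxide and cut the tether. The dioxygenated aryl aldehyde is the harder carbonyl to reduce, so the wrong ketyl would form first. Benzylic oxidation and methylation would still follow, so nothing is saved.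
- Comparison: in the chosen route C2 is not a stereocentre until the ring closes, so it cannot be lost beforehand.

Key step: step 8

Assumption: Rh2(PTTL)4, dirhodium tetrakis[N-phthaloyl-tert-leucinate], of the appropriate hand, is taken to deliver the 2S configuration; the sense of induction is not assigned in advance.

## Route

Step 1
Reactants: 1 syringaldehyde
Product: 2 4-benzyloxy-3,5-dimethoxybenzaldehyde
Conditions: BnBr, K2CO3, DMF, 60 °C
Reagents that add atoms: benzyl bromide, BrCc1ccccc1
Why: Williamson etherification of the only phenol; the benzyl group masks the future 6-OH until hydrogenolysis.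

Step 2
Reactants: 2 4-benzyloxy-3,5-dimethoxybenzaldehyde
Product: 4 4-benzyloxy-3,5-dimethoxyphenol, via aryl formate 3 (not isolated)
Conditions: mCPBA, CH2Cl2, 0 °C to rt; aq Na2S2O3 wash; then Et3N (cat.), MeOH, rt
Reagents that add atoms: mCPBA, OOC(=O)c1cccc(Cl)c1
Why: Baeyer-Villiger (Dakin-type) oxidation; the electron-rich aryl group migrates in preference to hydrogen, and the formate is cleaved by methanolysis after excess peracid is destroyed, so the phenol is not over-oxidised.

Step 3
Reactants: 4 4-benzyloxy-3,5-dimethoxyphenol
Product: 6 3-benzyloxy-6-hydroxy-2,4-dimethoxybenzaldehyde, via salicyl alcohol 5 (not isolated)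
Conditions: MgCl2, Et3N, (CH2O)n, MeCN, reflux; aq HCl work-up
Reagents that add atoms: paraformaldehyde (as formaldehyde), C=O
Why: Magnesium-mediated ortho-formylation: the magnesium phenoxide delivers formaldehyde to the ortho carbon and a second formaldehyde oxidises the salicyl alcohol by hydride transfer; the two ortho positions of 4 are equivalent, so only over-formylation has to be avoided by stoichiometry.

Step 4
Reactants: 7 (3-benzyloxy-4-methoxyphenyl)methanol
Product: 8 2-benzyloxy-4-(bromomethyl)-1-methoxybenzene
Conditions: PBr3, Et2O, 0 °C; used without storage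
Reagents that add atoms: phosphorus tribromide, BrP(Br)Br
Why: Standard conversion of a benzylic alcohol into the bromide; the electron-rich bromide is used at once because it ionises easily.

Step 5
Reactants: 6 3-benzyloxy-6-hydroxy-2,4-dimethoxybenzaldehyde; 8 2-benzyloxy-4-(bromomethyl)-1-methoxybenzene
Product: 9 3-benzyloxy-6-[(3-benzyloxy-4-methoxyphenyl)methoxy]-2,4-dimethoxybenzaldehyde
Conditions: K2CO3, DMF, rt
Reagents that add atoms: none
Why: Williamson etherification of the acidic salicylaldehyde phenol with a reactive benzylic bromide; this forms the O1-C2 bond and joins rings A and B.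

Step 6
Reactants: 9 3-benzyloxy-6-[(3-benzyloxy-4-methoxyphenyl)methoxy]-2,4-dimethoxybenzaldehyde
Product: 10 3-benzyloxy-6-[(3-benzyloxy-4-methoxyphenyl)methoxy]-2,4-dimethoxybenzoic acid
Conditions: NaClO2, NaH2PO4, 2-methyl-2-butene (excess), t-BuOH/THF/H2O, 0 °C to rt
Reagents that add atoms: sodium chlorite, [Na+].[O-]Cl=O
Why: Pinnick oxidation; the buffered medium spares the acid-labile arylmethyl ether and the alkene scavenger removes hypochlorous acid before it can chlorinate C8 of the electron-rich ring.

Step 7
Reactants: 10 3-benzyloxy-6-[(3-benzyloxy-4-methoxyphenyl)methoxy]-2,4-dimethoxybenzoic acid; 11 trimethylsilyldiazomethane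
Product: 13 1-[3-benzyloxy-6-[(3-benzyloxy-4-methoxyphenyl)methoxy]-2,4-dimethoxyphenyl]-2-diazoethan-1-one, via acid chloride 12 (not isolated)
Conditions: 1-chloro-N,N,2-trimethylprop-1-en-1-amine, CH2Cl2, 0 °C; then 11 (2.5 equiv), MeCN/THF, 0 °C to rt
Reagents that add atoms: 1-chloro-N,N,2-trimethylprop-1-en-1-amine, CC(C)=C(Cl)N(C)C (gives the chlorine of 12; no atom of it remains in 13)
Why: The chloroenamine makes the acid chloride without releasing HCl, which protects the arylmethyl ether; C-acylation of the silyl diazomethane followed by loss of the silyl group to chloride (the first half of an Arndt-Eistert sequence) gives the diazomethyl ketone, and the acid chloride is chosen because a di-ortho-substituted acid reacts at the wrong carbonyl of a mixed anhydride.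

Step 8
Reactants: 13 1-[3-benzyloxy-6-[(3-benzyloxy-4-methoxyphenyl)methoxy]-2,4-dimethoxyphenyl]-2-diazoethan-1-one
Product: 14 (2S)-6-benzyloxy-2-(3-benzyloxy-4-methoxyphenyl)-5,7-dimethoxychroman-4-one
Conditions: Rh2(PTTL)4 (2 mol %, the enantiomer that delivers 2S), CH2Cl2, 4 Å MS, -20 to 0 °C, slow addition of 13
Reagents that add atoms: none
Why: Rh2(PTTL)4, a complex of two divalent rhodium atoms, decomposes 13 with loss of nitrogen to an electrophilic acylcarbene bound to one rhodium. The carbene carbon (C3) then inserts into a benzylic C-H bond of the ortho arylmethoxy group in one asynchronous step, hydride-like transfer running ahead of C2-C3 bond formation, and the catalyst is released. The closest known reaction type is the dirhodium-carboxylate-catalysed intramolecular C-H insertion of ortho-alkoxyaryl diazo ketones to chroman-4-ones, including its enantioselective form with chiral carboxylate ligands. Ring C closes by 1,6-insertion through a six-membered cyclic transition state (C3, C4, C4a, C8a, O1, C2), the only one open to the carbene because the fifth atom of the tether is the oxygen itself. C2 is the single new stereocentre; it is set by the chiral pocket of the four N-phthaloyl-tert-leucinate ligands, which must select the pro-S benzylic hydrogen, and insertion with retention then gives 2S. The step needs chemoselectivity for C-H insertion over attack of the ether oxygen on the carbene (oxonium ylide, then 1,2-shift of the benzylic group) and site selectivity over the C-H bonds of the methoxy group on the other side of the ketone. The substrate helps on both counts: the C2-H bond is activated by O1 and by the para-methoxy group of ring B, O1 is a weakly basic aryl ether oxygen facing a bulky catalyst, the competing methyl C-H bonds are primary, and the two O-benzyl groups can only be reached through rings of seven or more atoms. Slow addition at high dilution suppresses carbene dimerisation.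

Step 9
Reactants: 14 (2S)-6-benzyloxy-2-(3-benzyloxy-4-methoxyphenyl)-5,7-dimethoxychroman-4-one
Product: 15 (2S)-6-benzyloxy-2-(3-benzyloxy-4-methoxyphenyl)-4-(tert-butyldimethylsilyloxy)-5,7-dimethoxy-2H-chromene
Conditions: Et3N, then TBSOTf, CH2Cl2, -78 to 0 °C
Reagents that add atoms: tert-butyldimethylsilyl trifluoromethanesulfonate, CC(C)(C)[Si](C)(C)OS(=O)(=O)C(F)(F)F
Why: Soft enolisation: O-silylation of the C4 carbonyl followed by deprotonation at C3 by the amine gives the silyl enol ether without a free enolate, which avoids the E1cB opening of ring C that would erase C2.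

Step 10
Reactants: 15 (2S)-6-benzyloxy-2-(3-benzyloxy-4-methoxyphenyl)-4-(tert-butyldimethylsilyloxy)-5,7-dimethoxy-2H-chromene
Product: 17 (2R,3R)-6-benzyloxy-2-(3-benzyloxy-4-methoxyphenyl)-3-hydroxy-5,7-dimethoxychroman-4-one, via silyloxy epoxide 16 (not isolated)
Conditions: DMDO, acetone/CH2Cl2, -40 °C; then HF·pyridine, THF, 0 °C
Reagents that add atoms: dimethyldioxirane, CC1(C)OO1
Why: Rubottom oxidation: the dioxirane epoxidises the enol ether on the face away from the C2 aryl group and fluoride opens the silyloxy epoxide to the hydroxy ketone, so the 3-hydroxyl is trans to the aryl group (3R), which is also the more stable arrangement; C2 is untouched and is now called R only because C3 outranks the aryl group.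

Step 11
Reactants: 17 (2R,3R)-6-benzyloxy-2-(3-benzyloxy-4-methoxyphenyl)-3-hydroxy-5,7-dimethoxychroman-4-one
Product: 18 (2R,3R)-6-benzyloxy-2-(3-benzyloxy-4-methoxyphenyl)-3,5,7-trimethoxychroman-4-one
Conditions: Me3OBF4, 1,8-bis(dimethylamino)naphthalene, 4 Å MS, CH2Cl2, 0 °C to rt
Reagents that add atoms: trimethyloxonium tetrafluoroborate, C[O+](C)C.F[B-](F)(F)F
Why: O-Methylation with an oxonium salt and a non-nucleophilic amine base, the usual method for base-sensitive hydroxy ketones; no enolate forms, so C3 is not epimerised, ring C does not open and the ketol is not oxidised to the flavonol.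

Step 12
Reactants: 18 (2R,3R)-6-benzyloxy-2-(3-benzyloxy-4-methoxyphenyl)-3,5,7-trimethoxychroman-4-one
Product: 19 (2R,3R)-6-hydroxy-2-(3-hydroxy-4-methoxyphenyl)-3,5,7-trimethoxychroman-4-one
Conditions: H2 (1 atm), Pd/C, EtOAc/MeOH, rt
Reagents that add atoms: none
Why: Hydrogenolysis of the two aryl benzyl ethers; under these mild conditions the benzylic C2-O1 bond of ring C and the aryl ketone react much more slowly, and the methyl ethers are inert.

Step 13
Reactants: 19 (2R,3R)-6-hydroxy-2-(3-hydroxy-4-methoxyphenyl)-3,5,7-trimethoxychroman-4-one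
Product: 20 (2R,3R)-5,6-dihydroxy-2-(3-hydroxy-4-methoxyphenyl)-3,7-dimethoxychroman-4-one
Conditions: BCl3 (4 equiv), CH2Cl2, -78 to 0 °C; then H2O
Reagents that add atoms: none
Why: Chelation-controlled demethylation: boron bridges the C4 carbonyl and the peri 5-methoxy oxygen in a six-membered chelate and chloride removes that methyl group, while the 7-, 4'- and 3-methyl ethers lack this arrangement and should react much more slowly at or below 0 °C; the boron aryloxides are hydrolysed on work-up.

## Compound list

1 | syringaldehyde (4-hydroxy-3,5-dimethoxybenzaldehyde) | COc1cc(C=O)cc(OC)c1O | starting material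
2 | 4-benzyloxy-3,5-dimethoxybenzaldehyde | COc1cc(C=O)cc(OC)c1OCc1ccccc1 | intermediate
3 | 4-benzyloxy-3,5-dimethoxyphenyl formate | COc1cc(OC=O)cc(OC)c1OCc1ccccc1 | intermediate (not isolated)
4 | 4-benzyloxy-3,5-dimethoxyphenol | COc1cc(O)cc(OC)c1OCc1ccccc1 | intermediate
5 | 4-benzyloxy-2-(hydroxymethyl)-3,5-dimethoxyphenol | COc1cc(O)c(CO)c(OC)c1OCc1ccccc1 | intermediate (not isolated)
6 | 3-benzyloxy-6-hydroxy-2,4-dimethoxybenzaldehyde | COc1cc(O)c(C=O)c(OC)c1OCc1ccccc1 | intermediate
7 | (3-benzyloxy-4-methoxyphenyl)methanol | COc1ccc(CO)cc1OCc1ccccc1 | starting material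
8 | 2-benzyloxy-4-(bromomethyl)-1-methoxybenzene | COc1ccc(CBr)cc1OCc1ccccc1 | intermediate
9 | 3-benzyloxy-6-[(3-benzyloxy-4-methoxyphenyl)methoxy]-2,4-dimethoxybenzaldehyde | COc1ccc(COc2cc(OC)c(OCc3ccccc3)c(OC)c2C=O)cc1OCc1ccccc1 | intermediate
10 | 3-benzyloxy-6-[(3-benzyloxy-4-methoxyphenyl)methoxy]-2,4-dimethoxybenzoic acid | COc1ccc(COc2cc(OC)c(OCc3ccccc3)c(OC)c2C(=O)O)cc1OCc1ccccc1 | intermediate
11 | trimethylsilyldiazomethane | C[Si](C)(C)C=[N+]=[N-] | starting material
12 | 3-benzyloxy-6-[(3-benzyloxy-4-methoxyphenyl)methoxy]-2,4-dimethoxybenzoyl chloride | COc1ccc(COc2cc(OC)c(OCc3ccccc3)c(OC)c2C(=O)Cl)cc1OCc1ccccc1 | intermediate (not isolated)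
13 | 1-[3-benzyloxy-6-[(3-benzyloxy-4-methoxyphenyl)methoxy]-2,4-dimethoxyphenyl]-2-diazoethan-1-one | COc1ccc(COc2cc(OC)c(OCc3ccccc3)c(OC)c2C(=O)C=[N+]=[N-])cc1OCc1ccccc1 | intermediate
14 | (2S)-6-benzyloxy-2-(3-benzyloxy-4-methoxyphenyl)-5,7-dimethoxychroman-4-one | COc1ccc([C@H]2Oc3cc(OC)c(OCc4ccccc4)c(OC)c3C(=O)C2)cc1OCc1ccccc1 | intermediate
15 | (2S)-6-benzyloxy-2-(3-benzyloxy-4-methoxyphenyl)-4-(tert-butyldimethylsilyloxy)-5,7-dimethoxy-2H-chromene | COc1ccc([C@H]2Oc3cc(OC)c(OCc4ccccc4)c(OC)c3C(O[Si](C)(C)C(C)(C)C)=C2)cc1OCc1ccccc1 | intermediate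
16 | (2R,3R,4R)-6-benzyloxy-2-(3-benzyloxy-4-methoxyphenyl)-4-(tert-butyldimethylsilyloxy)-3,4-epoxy-5,7-dimethoxychromane (epoxide oxygen anti to the 2-aryl group) | COc1ccc([C@H]2Oc3cc(OC)c(OCc4ccccc4)c(OC)c3[C@]3(O[Si](C)(C)C(C)(C)C)O[C@H]23)cc1OCc1ccccc1 | intermediate (not isolated)
17 | (2R,3R)-6-benzyloxy-2-(3-benzyloxy-4-methoxyphenyl)-3-hydroxy-5,7-dimethoxychroman-4-one | COc1ccc([C@H]2Oc3cc(OC)c(OCc4ccccc4)c(OC)c3C(=O)[C@@H]2O)cc1OCc1ccccc1 | intermediate
18 | (2R,3R)-6-benzyloxy-2-(3-benzyloxy-4-methoxyphenyl)-3,5,7-trimethoxychroman-4-one | COc1ccc([C@H]2Oc3cc(OC)c(OCc4ccccc4)c(OC)c3C(=O)[C@@H]2OC)cc1OCc1ccccc1 | intermediate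
19 | (2R,3R)-6-hydroxy-2-(3-hydroxy-4-methoxyphenyl)-3,5,7-trimethoxychroman-4-one | COc1ccc([C@H]2Oc3cc(OC)c(O)c(OC)c3C(=O)[C@@H]2OC)cc1O | intermediate
20 | (2R,3R)-5,6-dihydroxy-2-(3-hydroxy-4-methoxyphenyl)-3,7-dimethoxychroman-4-one | COc1ccc([C@H]2Oc3cc(OC)c(O)c(O)c3C(=O)[C@@H]2OC)cc1O | target

## Step count and least certain steps

Total: 13 steps. Longest linear sequence: 12 steps (steps 1 to 3 and 5 to 13, from 1 to 20); step 4 is the side branch.

**Step 8 (key step).** Two things are most likely to go wrong.
- The carbene may be diverted to the ether oxygen (oxonium ylide formation and 1,2-migration of the benzylic group) instead of inserting into C-H.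
- Discrimination between the two enantiotopic hydrogens may be weak, because a carbene with only one acceptor group reacts through an early, loosely organised transition state.

The fallback sets out from 6 and comes back at 14.
- Excess MeMgBr in THF adds to 6 to give 4-benzyloxy-2-(1-hydroxyethyl)-3,5-dimethoxyphenol F1.
- MnO2 in CH2Cl2 oxidises the benzylic carbinol to 1-(3-benzyloxy-6-hydroxy-2,4-dimethoxyphenyl)ethanone F2.
- Heating with N,N-dimethylformamide dimethyl acetal gives (E)-1-(3-benzyloxy-6-hydroxy-2,4-dimethoxyphenyl)-3-(dimethylamino)prop-2-en-1-one F3.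
- Acid closes this, with loss of dimethylamine, to 6-benzyloxy-5,7-dimethoxy-4H-chromen-4-one F4.
- Conjugate addition of commercial (3-benzyloxy-4-methoxyphenyl)boronic acid to F4 gives 14. It uses Pd(OCOCF3)2 and a chiral 4-tert-butyl-2-(pyridin-2-yl)oxazoline ligand (the enantiomer that delivers 2S), a known enantioselective route to flavanones. Here C2 is set as the C2-aryl bond forms and no carbene is involved.

**Step 7.** The chloride of a 2,6-dialkoxybenzoic acid ionises easily. The likely failures are intramolecular acylation of ring B, loss of the acid-labile arylmethyl ether, or sluggish C-acylation of the silyl diazomethane at the hindered carbonyl.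

The fallback sets out from 9 and comes back at 13.
- MeMgBr adds to 9 to give 1-[3-benzyloxy-6-[(3-benzyloxy-4-methoxyphenyl)methoxy]-2,4-dimethoxyphenyl]ethanol F5.
- Dess-Martin periodinane gives 1-[3-benzyloxy-6-[(3-benzyloxy-4-methoxyphenyl)methoxy]-2,4-dimethoxyphenyl]ethanone F6.
- LiN(SiMe3)2 and 2,2,2-trifluoroethyl trifluoroacetate give 1-[3-benzyloxy-6-[(3-benzyloxy-4-methoxyphenyl)methoxy]-2,4-dimethoxyphenyl]-4,4,4-trifluorobutane-1,3-dione F7.
- Methanesulfonyl azide, Et3N and water in MeCN transfer the diazo group with loss of the trifluoroacetyl group to give 13. No acyl chloride is needed.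

**Step 10 (with step 9 before it).** The likely failures are erosion of C2 by reversible opening of ring C while the ketone is activated, oxidation on the wrong face of the enol ether, or over-oxidation of the electron-rich arenes.

The fallback sets out from 14 and comes back at 17, and it uses no enol derivative.
- NaBH4 reduces 14 to the 2,4-cis alcohol (2S,4S)-6-benzyloxy-2-(3-benzyloxy-4-methoxyphenyl)-5,7-dimethoxychroman-4-ol F8.
- Martin sulfurane dehydrates it to (2S)-6-benzyloxy-2-(3-benzyloxy-4-methoxyphenyl)-5,7-dimethoxy-2H-chromene F9.
- OsO4 (catalytic) with N-methylmorpholine N-oxide adds both hydroxyls on the face away from the aryl group to give the 2,3-trans-3,4-cis diol (2R,3S,4S)-6-benzyloxy-2-(3-benzyloxy-4-methoxyphenyl)-5,7-dimethoxychromane-3,4-diol F10.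
- MnO2 oxidises only the benzylic C4 carbinol to give 17.

**Step 13.** The likely failures are over-demethylation at O7 (assisted by boron bound to the free 6-hydroxyl) or at O3, and Lewis-acid ionisation of the C2-O1 bond with epimerisation at C2.

The fallback sets out from 18 and comes back to the route at 20, bypassing 19. It reverses the order of the last two operations and uses a different cleavage mechanism.
- MgI2·OEt2 in warm toluene chelates the C4 carbonyl and the 5-methoxy oxygen, and iodide removes that methyl group while the benzyl ethers stay. This gives (2R,3R)-6-benzyloxy-2-(3-benzyloxy-4-methoxyphenyl)-5-hydroxy-3,7-dimethoxychroman-4-one F11.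
- Hydrogenolysis over Pd/C then gives 20. No free 6-hydroxyl is present during the demethylation.

## Further compounds

F1 | step 8 | 4-benzyloxy-2-(1-hydroxyethyl)-3,5-dimethoxyphenol (racemic) | COc1cc(O)c(C(C)O)c(OC)c1OCc1ccccc1
F2 | step 8 | 1-(3-benzyloxy-6-hydroxy-2,4-dimethoxyphenyl)ethanone | COc1cc(O)c(C(C)=O)c(OC)c1OCc1ccccc1
F3 | step 8 | (E)-1-(3-benzyloxy-6-hydroxy-2,4-dimethoxyphenyl)-3-(dimethylamino)prop-2-en-1-one | COc1cc(O)c(C(=O)/C=C/N(C)C)c(OC)c1OCc1ccccc1
F4 | step 8 | 6-benzyloxy-5,7-dimethoxy-4H-chromen-4-one | COc1cc2occc(=O)c2c(OC)c1OCc1ccccc1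
F5 | step 7 | 1-[3-benzyloxy-6-[(3-benzyloxy-4-methoxyphenyl)methoxy]-2,4-dimethoxyphenyl]ethanol (racemic) | COc1ccc(COc2cc(OC)c(OCc3ccccc3)c(OC)c2C(C)O)cc1OCc1ccccc1
F6 | step 7 | 1-[3-benzyloxy-6-[(3-benzyloxy-4-methoxyphenyl)methoxy]-2,4-dimethoxyphenyl]ethanone | COc1ccc(COc2cc(OC)c(OCc3ccccc3)c(OC)c2C(C)=O)cc1OCc1ccccc1
F7 | step 7 | 1-[3-benzyloxy-6-[(3-benzyloxy-4-methoxyphenyl)methoxy]-2,4-dimethoxyphenyl]-4,4,4-trifluorobutane-1,3-dione | COc1ccc(COc2cc(OC)c(OCc3ccccc3)c(OC)c2C(=O)CC(=O)C(F)(F)F)cc1OCc1ccccc1
F8 | step 10 | (2S,4S)-6-benzyloxy-2-(3-benzyloxy-4-methoxyphenyl)-5,7-dimethoxychroman-4-ol (2,4-cis) | COc1ccc([C@H]2Oc3cc(OC)c(OCc4ccccc4)c(OC)c3[C@@H](O)C2)cc1OCc1ccccc1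
F9 | step 10 | (2S)-6-benzyloxy-2-(3-benzyloxy-4-methoxyphenyl)-5,7-dimethoxy-2H-chromene | COc1ccc([C@H]2Oc3cc(OC)c(OCc4ccccc4)c(OC)c3C=C2)cc1OCc1ccccc1
F10 | step 10 | (2R,3S,4S)-6-benzyloxy-2-(3-benzyloxy-4-methoxyphenyl)-5,7-dimethoxychromane-3,4-diol (2,3-trans-3,4-cis) | COc1ccc([C@H]2Oc3cc(OC)c(OCc4ccccc4)c(OC)c3[C@H](O)[C@@H]2O)cc1OCc1ccccc1
F11 | step 13 | (2R,3R)-6-benzyloxy-2-(3-benzyloxy-4-methoxyphenyl)-5-hydroxy-3,7-dimethoxychroman-4-one | COc1ccc([C@H]2Oc3cc(OC)c(OCc4ccccc4)c(O)c3C(=O)[C@@H]2OC)cc1OCc1ccccc1
A1 | alternative 1 | (2R,3R)-2-(3-benzyloxy-4-methoxyphenyl)-6,7-di-tert-butoxy-5-hydroxy-3-methoxychroman-4-one | COc1ccc([C@H]2Oc3cc(OC(C)(C)C)c(OC(C)(C)C)c(O)c3C(=O)[C@@H]2OC)cc1OCc1ccccc1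
A2 | alternative 1 | (2R,3R)-2-(3-benzyloxy-4-methoxyphenyl)-6-(diazoacetyl)-3-methoxy-2,3-dihydro-4H-pyran-4-one | COc1ccc([C@H]2OC(C(=O)C=[N+]=[N-])=CC(=O)[C@@H]2OC)cc1OCc1ccccc1
A3 | alternative 1 | di-tert-butoxyethyne | CC(C)(C)OC#COC(C)(C)C
A4 | alternative 2 | (2R,3S,4S)-6-benzyloxy-2-(3-benzyloxy-4-methoxyphenyl)-3,5,7-trimethoxychroman-4-ol (2,3-trans, C2 and C3 placed as in the target) | COc1ccc([C@H]2Oc3cc(OC)c(OCc4ccccc4)c(OC)c3[C@H](O)[C@@H]2OC)cc1OCc1ccccc1
A5 | alternative 2 | 1-(3-benzyloxy-6-bromo-2,4-dimethoxyphenyl)-3-(3-benzyloxy-4-methoxyphenyl)-2-methoxypropane-1,3-diol, configured as in A4 | COc1ccc([C@@H](O)[C@@H](OC)[C@@H](O)c2c(Br)cc(OC)c(OCc3ccccc3)c2OC)cc1OCc1ccccc1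
A6 | alternative 3 | (2R,3S,4S)-6-benzyloxy-2-(3-benzyloxy-4-methoxyphenyl)-5,7-dimethoxychromane-3,4-diol (2,3-trans-3,4-cis) | COc1ccc([C@H]2Oc3cc(OC)c(OCc4ccccc4)c(OC)c3[C@H](O)[C@@H]2O)cc1OCc1ccccc1
A7 | alternative 3 | (2R)-2-(3-benzyloxy-4-methoxyphenyl)-2-(4-benzyloxy-2-formyl-3,5-dimethoxyphenoxy)acetaldehyde | COc1ccc([C@H](C=O)Oc2cc(OC)c(OCc3ccccc3)c(OC)c2C=O)cc1OCc1ccccc1
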